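**Plan**

- Numbering: ring A (3-hydroxy-4-methoxyphenyl)–C7–C8(C9H2OBz)–C8'(C9'H2OBz)–C7'–ring B (C1'–C6', OMe on C3', OH on C4').
- Enabling feature: on ring B the C4' oxygen is para and the C3' methoxy meta to C7'. This is the pattern of a 4-alkyl-2-methoxycyclohex-2-enone (C4'=O, C3'–OMe, alkyl on C1') one dehydrogenation below the arene, so ring B can be grown on the chain.
- Retrosynthesis: remove the ring A benzyl ether, return ring B to the enone, cut C1'–C6' and C2'–C3' (aldehyde C8'–C7'–C1'H2–C2'HO plus 1-methoxybut-3-en-2-one). Then go back through the alkene, the dibenzoate and a trans lactone, and cut C8–C8' (3-arylpropanal plus (E)-1-nitrohexa-1,5-diene).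
- Forward: ring A enters as an aryl bromide; the chain is joined at C8–C8' by an organocatalytic Michael addition; C9/C9' pass through lactone and diol to the dibenzoate; alkene cleavage gives the aldehyde; ring B is annulated, aromatised, and the benzyl ether is removed.
- Stereochemistry: C8 (R) and C8' (R) are set together, syn, in the one Michael step by (S)-α,α-diphenylprolinol trimethylsilyl ether. No later step needs stereocontrol, and the ring B stereocentre made in the annulation disappears on aromatisation.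

Key step: step 12

Assumption: the (S)-configured prolinol catalyst is taken to give the (8R,8'R) syn adduct, as its usual facial preference with α-unbranched aldehydes and (E)-nitroalkenes predicts; if the opposite sense were found, the (R)-catalyst would be used.

**Route**

Step 1
Reactants: 1 5-bromo-2-methoxyphenol
Product: 2 2-(benzyloxy)-4-bromo-1-methoxybenzene
Conditions: BnBr, K2CO3, DMF, rt
Reagents that add atoms: benzyl bromide, BrCc1ccccc1
Why: Williamson etherification of the phenoxide; the benzyl ether keeps the ring A phenol out of the later nitrosation, hydride, acylation and oxidation steps and is removable by hydrogenolysis at the end.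

Step 2
Reactants: 2 2-(benzyloxy)-4-bromo-1-methoxybenzene; 3 allyl alcohol
Product: 5 3-[3-(benzyloxy)-4-methoxyphenyl]propanal, via enol 4 (not isolated)
Conditions: Pd(OAc)2 (cat.), Bu4NCl, NaHCO3, DMF, 80 °C
Reagents that add atoms: none
Why: Heck arylation of an allylic alcohol under ligand-free phase-transfer conditions: the aryl group adds to the terminal alkene carbon, β-hydride elimination towards the carbinol carbon gives the enol, and tautomerisation gives the saturated aldehyde.

Step 3
Reactants: 6 pent-4-enal; 7 nitromethane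
Product: 8 1-nitrohex-5-en-2-ol (racemic)
Conditions: MeNO2 (excess), KOtBu (cat.), THF/tBuOH, 0 °C to rt
Reagents that add atoms: none
Why: Henry (nitroaldol) addition of the nitronate to an unhindered aliphatic aldehyde; the carbinol centre is destroyed in the next step, so it needs no control.

Step 4
Reactants: 8 1-nitrohex-5-en-2-ol
Product: 10 (E)-1-nitrohexa-1,5-diene, via mesylate 9 (not isolated)
Conditions: MsCl, Et3N, CH2Cl2, 0 °C; used fresh
Reagents that add atoms: none
Why: O-sulfonylation followed by E1cB elimination through the nitronate, which gives the conjugated nitroalkene as the thermodynamically preferred E isomer.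

Step 5
Reactants: 5 3-[3-(benzyloxy)-4-methoxyphenyl]propanal (1.5 equiv); 10 (E)-1-nitrohexa-1,5-diene
Product: 12 (2R,3R)-2-[3-(benzyloxy)-4-methoxybenzyl]-3-(nitromethyl)hept-6-enal, via enamine 11 (not isolated)
Conditions: (S)-α,α-diphenylprolinol trimethylsilyl ether (10 mol %), 4-nitrophenol (10 mol %), toluene, 0 °C to rt
Reagents that add atoms: none
Why: enamine-catalysed asymmetric Michael addition of an aldehyde to a nitroalkene: the (E)-enamine 11, shielded on one face by the CPh2(OSiMe3) group, adds through the open synclinal transition state, so C8 and C8' are formed together as the syn (R,R) pair under catalyst control.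

Step 6
Reactants: 12 (2R,3R)-2-[3-(benzyloxy)-4-methoxybenzyl]-3-(nitromethyl)hept-6-enal
Product: 13 (2R,3R)-2-[3-(benzyloxy)-4-methoxybenzyl]-3-(nitromethyl)hept-6-en-1-ol
Conditions: NaBH4, MeOH, 0 °C (on the crude adduct)
Reagents that add atoms: none
Why: chemoselective borohydride reduction of the aldehyde (nitro group and alkene untouched), done at once so that the epimerisable centre C8 is fixed as a carbinol-bearing carbon.

Step 7
Reactants: 13 (2R,3R)-2-[3-(benzyloxy)-4-methoxybenzyl]-3-(nitromethyl)hept-6-en-1-ol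
Product: 15 (3R,4R)-4-[3-(benzyloxy)-4-methoxybenzyl]-3-(but-3-en-1-yl)oxolan-2-one, via hydroxy acid 14 (not isolated)
Conditions: NaNO2, AcOH, DMSO, 35 °C; then aq. HCl work-up, TsOH (cat.), CH2Cl2, rt
Reagents that add atoms: water, O; sodium nitrite, [Na+].[O-]N=O
Why: nitrite-mediated oxidative Nef-type conversion of the primary nitro group into a carboxylic acid (by way of nitrolic acid and nitrile oxide), followed by 5-exo-trig lactonisation of the γ-hydroxy acid; the conditions are only weakly acidic and the trans lactone is the more stable arrangement, so C8' should keep its configuration.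

Step 8
Reactants: 15 (3R,4R)-4-[3-(benzyloxy)-4-methoxybenzyl]-3-(but-3-en-1-yl)oxolan-2-one
Product: 16 (2R,3R)-2-[3-(benzyloxy)-4-methoxybenzyl]-3-(but-3-en-1-yl)butane-1,4-diol
Conditions: LiAlH4, THF, 0 °C
Reagents that add atoms: none
Why: hydride reduction of a lactone to the 1,4-diol, fast at 0 °C and without effect on the benzyl ether, the alkene or either stereocentre.

Step 9
Reactants: 16 (2R,3R)-2-[3-(benzyloxy)-4-methoxybenzyl]-3-(but-3-en-1-yl)butane-1,4-diol
Product: 17 (2R,3R)-2-[3-(benzyloxy)-4-methoxybenzyl]-3-(but-3-en-1-yl)butane-1,4-diyl dibenzoate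
Conditions: BzCl, pyridine, DMAP (cat.), CH2Cl2, 0 °C to rt
Reagents that add atoms: benzoyl chloride, O=C(Cl)c1ccccc1
Why: DMAP-catalysed acylation of two unhindered primary alcohols, installing both benzoates of the target while the only phenol is still masked.

Step 10
Reactants: 17 (2R,3R)-2-[3-(benzyloxy)-4-methoxybenzyl]-3-(but-3-en-1-yl)butane-1,4-diyl dibenzoate
Product: 19 (2R,3R)-2-[3-(benzyloxy)-4-methoxybenzyl]-3-(3-oxopropyl)butane-1,4-diyl dibenzoate, via diol 18 (not isolated)
Conditions: OsO4 (cat.), NaIO4, 2,6-lutidine, 1,4-dioxane/H2O, rt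
Reagents that add atoms: osmium tetroxide, O=[Os](=O)(=O)=O; sodium periodate, [Na+].[O-]I(=O)(=O)=O
Why: Lemieux–Johnson oxidation: dihydroxylation of the only alkene and periodate cleavage of the glycol, chosen over ozone to spare the electron-rich ring A, with lutidine suppressing over-oxidation.

Step 11
Reactants: 20 methoxyacetyl chloride; 21 tributyl(vinyl)stannane
Product: 22 1-methoxybut-3-en-2-one
Conditions: PdCl2(PPh3)2 (cat.), CHCl3, 60 °C, BHT (trace); distilled and used fresh
Reagents that add atoms: none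
Why: Stille acylation (ketone synthesis from an acid chloride and a vinylstannane): oxidative addition of the acyl chloride to zerovalent palladium, vinyl transfer from tin and reductive elimination, with no free nucleophile present that could add to the sensitive enone.

Step 12
Reactants: 19 (2R,3R)-2-[3-(benzyloxy)-4-methoxybenzyl]-3-(3-oxopropyl)butane-1,4-diyl dibenzoate; 22 1-methoxybut-3-en-2-one (1.5 equiv)
Product: 26 (2R,3R)-2-[3-(benzyloxy)-4-methoxybenzyl]-3-[(3-methoxy-4-oxocyclohex-2-en-1-yl)methyl]butane-1,4-diyl dibenzoate (both epimers at the ring carbon), via pyrrolidine enamine 23 (not isolated), via ketoaldehyde 24 (not isolated), via aldol 25 (not isolated)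
Conditions: pyrrolidine (30 mol %), AcOH (30 mol %), CH2Cl2, 0 °C to rt; then TsOH·H2O (cat.), 4 Å molecular sieves, toluene, 60 °C
Reagents that add atoms: none
Why: Pyrrolidine condenses with the aldehyde of 19 to enamine 23, whose nucleophilic carbon (C1') adds to the terminal carbon of 22 (bond C1'–C6'), and hydrolysis returns the amine and the 1,5-ketoaldehyde 24. Acid then enolises the ketone towards its methoxy-bearing carbon, which attacks the aldehyde (bond C2'–C3') to give aldol 25, and loss of water gives the 2-methoxycyclohex-2-enone 26. The closest known reaction type is the amine-mediated Robinson annulation of α-unbranched aldehydes with vinyl ketones to 4-substituted cyclohexenones, here run with an alkoxymethyl vinyl ketone. Ring B closes in the 6-(enolendo)-exo-trig mode. The new stereocentre at C1' and the transient centres of 25 are left uncontrolled, since dehydration and the later aromatisation remove them, while C8 and C8' lie too far from any carbonyl to epimerise. The step needs mono-addition, secured because the aldehyde α-carbon is tertiary after one Michael addition and forms an enamine only slowly, and closure through the CH2OMe carbon, secured because every other enol or enamine carbon would have to form a four-membered ring; this places the methoxy group next to the carbonyl.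

Step 13
Reactants: 26 (2R,3R)-2-[3-(benzyloxy)-4-methoxybenzyl]-3-[(3-methoxy-4-oxocyclohex-2-en-1-yl)methyl]butane-1,4-diyl dibenzoate
Product: 28 (2R,3R)-2-[3-(benzyloxy)-4-methoxybenzyl]-3-(4-hydroxy-3-methoxybenzyl)butane-1,4-diyl dibenzoate, via dienone 27 (not isolated)
Conditions: Pd(O2CCF3)2 (5 mol %), 2-(dimethylamino)pyridine (10 mol %), TsOH·H2O (20 mol %), O2 (1 atm), DMSO, 80 °C
Reagents that add atoms: none
Why: palladium-catalysed aerobic dehydrogenation of a cyclohexenone to a phenol: the divalent palladium enolate at C5' (the only enolisable α-carbon) undergoes β-hydride elimination from C6' to the cross-conjugated dienone 27, which tautomerises through its C1'–H to the phenol, so both ring epimers converge on one arene with OH on C4' and OMe on C3'.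

Step 14
Reactants: 28 (2R,3R)-2-[3-(benzyloxy)-4-methoxybenzyl]-3-(4-hydroxy-3-methoxybenzyl)butane-1,4-diyl dibenzoate
Product: 29 (2R,3R)-2-(3-hydroxy-4-methoxybenzyl)-3-(4-hydroxy-3-methoxybenzyl)butane-1,4-diyl dibenzoate (CNP0306197.1)
Conditions: H2 (1 atm), Pd/C, EtOAc, rt
Reagents that add atoms: none
Why: catalytic hydrogenolysis of the aryl benzyl ether; the benzoates sit on non-benzylic primary carbons and are not cleaved, and no stereocentre is touched.

**Compound list**

1 | 5-bromo-2-methoxyphenol | COc1ccc(Br)cc1O | starting material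
2 | 2-(benzyloxy)-4-bromo-1-methoxybenzene | COc1ccc(Br)cc1OCc1ccccc1 | intermediate
3 | allyl alcohol (prop-2-en-1-ol) | C=CCO | starting material
4 | 3-[3-(benzyloxy)-4-methoxyphenyl]prop-1-en-1-ol (enol) | COc1ccc(CC=CO)cc1OCc1ccccc1 | intermediate
5 | 3-[3-(benzyloxy)-4-methoxyphenyl]propanal | COc1ccc(CCC=O)cc1OCc1ccccc1 | intermediate
6 | pent-4-enal | C=CCCC=O | starting material
7 | nitromethane | C[N+](=O)[O-] | starting material
8 | 1-nitrohex-5-en-2-ol (racemic) | C=CCCC(O)C[N+](=O)[O-] | intermediate
9 | 1-nitrohex-5-en-2-yl methanesulfonate | C=CCCC(OS(C)(=O)=O)C[N+](=O)[O-] | intermediate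
10 | (E)-1-nitrohexa-1,5-diene | C=CCC/C=C/[N+](=O)[O-] | intermediate
11 | (S)-1-{(E)-3-[3-(benzyloxy)-4-methoxyphenyl]prop-1-en-1-yl}-2-{diphenyl[(trimethylsilyl)oxy]methyl}pyrrolidine (enamine) | COc1ccc(C/C=C/N2CCC[C@H]2C(c2ccccc2)(c2ccccc2)O[Si](C)(C)C)cc1OCc1ccccc1 | intermediate
12 | (2R,3R)-2-[3-(benzyloxy)-4-methoxybenzyl]-3-(nitromethyl)hept-6-enal | COc1ccc(C[C@@H](C=O)[C@H](C[N+](=O)[O-])CCC=C)cc1OCc1ccccc1 | intermediate
13 | (2R,3R)-2-[3-(benzyloxy)-4-methoxybenzyl]-3-(nitromethyl)hept-6-en-1-ol | COc1ccc(C[C@@H](CO)[C@H](C[N+](=O)[O-])CCC=C)cc1OCc1ccccc1 | intermediate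
14 | (R)-2-{(R)-1-[3-(benzyloxy)-4-methoxyphenyl]-3-hydroxypropan-2-yl}hex-5-enoic acid | COc1ccc(C[C@@H](CO)[C@H](C(=O)O)CCC=C)cc1OCc1ccccc1 | intermediate
15 | (3R,4R)-4-[3-(benzyloxy)-4-methoxybenzyl]-3-(but-3-en-1-yl)oxolan-2-one (trans lactone) | COc1ccc(C[C@H]2COC(=O)[C@@H]2CCC=C)cc1OCc1ccccc1 | intermediate
16 | (2R,3R)-2-[3-(benzyloxy)-4-methoxybenzyl]-3-(but-3-en-1-yl)butane-1,4-diol | COc1ccc(C[C@@H](CO)[C@H](CO)CCC=C)cc1OCc1ccccc1 | intermediate
17 | (2R,3R)-2-[3-(benzyloxy)-4-methoxybenzyl]-3-(but-3-en-1-yl)butane-1,4-diyl dibenzoate | COc1ccc(C[C@@H](COC(=O)c2ccccc2)[C@H](COC(=O)c2ccccc2)CCC=C)cc1OCc1ccccc1 | intermediate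
18 | (2R,3R)-2-[3-(benzyloxy)-4-methoxybenzyl]-3-(3,4-dihydroxybutyl)butane-1,4-diyl dibenzoate (both carbinol epimers) | COc1ccc(C[C@@H](COC(=O)c2ccccc2)[C@H](COC(=O)c2ccccc2)CCC(O)CO)cc1OCc1ccccc1 | intermediate
19 | (2R,3R)-2-[3-(benzyloxy)-4-methoxybenzyl]-3-(3-oxopropyl)butane-1,4-diyl dibenzoate | COc1ccc(C[C@@H](COC(=O)c2ccccc2)[C@H](COC(=O)c2ccccc2)CCC=O)cc1OCc1ccccc1 | intermediate
20 | methoxyacetyl chloride | COCC(=O)Cl | starting material
21 | tributyl(vinyl)stannane | C=C[Sn](CCCC)(CCCC)CCCC | starting material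
22 | 1-methoxybut-3-en-2-one | COCC(=O)C=C | intermediate
23 | (2R,3R)-2-[3-(benzyloxy)-4-methoxybenzyl]-3-[(E)-3-(pyrrolidin-1-yl)prop-2-en-1-yl]butane-1,4-diyl dibenzoate (enamine) | COc1ccc(C[C@@H](COC(=O)c2ccccc2)[C@H](COC(=O)c2ccccc2)C/C=C/N2CCCC2)cc1OCc1ccccc1 | intermediate
24 | (2R,3R)-2-[3-(benzyloxy)-4-methoxybenzyl]-3-(2-formyl-6-methoxy-5-oxohexyl)butane-1,4-diyl dibenzoate (both epimers at the formyl-bearing carbon) | COc1ccc(C[C@@H](COC(=O)c2ccccc2)[C@H](COC(=O)c2ccccc2)CC(C=O)CCC(=O)COC)cc1OCc1ccccc1 | intermediate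
25 | (2R,3R)-2-[3-(benzyloxy)-4-methoxybenzyl]-3-[(2-hydroxy-3-methoxy-4-oxocyclohexyl)methyl]butane-1,4-diyl dibenzoate (diastereomer mixture in the new ring) | COc1ccc(C[C@@H](COC(=O)c2ccccc2)[C@H](COC(=O)c2ccccc2)CC2CCC(=O)C(OC)C2O)cc1OCc1ccccc1 | intermediate
26 | (2R,3R)-2-[3-(benzyloxy)-4-methoxybenzyl]-3-[(3-methoxy-4-oxocyclohex-2-en-1-yl)methyl]butane-1,4-diyl dibenzoate (both epimers at the ring carbon) | COc1ccc(C[C@@H](COC(=O)c2ccccc2)[C@H](COC(=O)c2ccccc2)CC2CCC(=O)C(OC)=C2)cc1OCc1ccccc1 | intermediate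
27 | (2R,3R)-2-[3-(benzyloxy)-4-methoxybenzyl]-3-[(3-methoxy-4-oxocyclohexa-2,5-dien-1-yl)methyl]butane-1,4-diyl dibenzoate (dienone) | COc1ccc(C[C@@H](COC(=O)c2ccccc2)[C@H](COC(=O)c2ccccc2)CC2C=CC(=O)C(OC)=C2)cc1OCc1ccccc1 | intermediate
28 | (2R,3R)-2-[3-(benzyloxy)-4-methoxybenzyl]-3-(4-hydroxy-3-methoxybenzyl)butane-1,4-diyl dibenzoate | COc1ccc(C[C@@H](COC(=O)c2ccccc2)[C@H](COC(=O)c2ccccc2)Cc2ccc(O)c(OC)c2)cc1OCc1ccccc1 | intermediate
29 | (2R,3R)-2-(3-hydroxy-4-methoxybenzyl)-3-(4-hydroxy-3-methoxybenzyl)butane-1,4-diyl dibenzoate | COc1ccc(C[C@@H](COC(=O)c2ccccc2)[C@H](COC(=O)c2ccccc2)Cc2ccc(O)c(OC)c2)cc1O | target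

**Step count**

Total step count: 14. Longest linear sequence: 11 steps (1, 2, 5, 6, 7, 8, 9, 10, 12, 13, 14).

**Steps most likely to fail**

1. Step 12. Under amine catalysis the vinyl ketone may oligomerise and the aldehyde may self-condense faster than the cross Michael addition, or the cyclodehydration may stall. The fallback sets out from 19 and returns at 26. Aldehyde 19 would be converted (Me3SiCl, Et3N, NaI, MeCN) into its trimethylsilyl enol ether, (2R,3R)-2-[3-(benzyloxy)-4-methoxybenzyl]-3-{3-[(trimethylsilyl)oxy]prop-2-en-1-yl}butane-1,4-diyl dibenzoate F1. This would be added to 22 in a TiCl4-promoted Mukaiyama–Michael reaction (CH2Cl2, −78 °C), so that no amine is present while the C1'–C6' bond forms. Aqueous work-up should release ketoaldehyde 24, isolated this time, and acid-catalysed aldol condensation (TsOH, toluene, molecular sieves) would close C2'–C3' to give 26.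

2. Step 13. The palladium catalyst may aggregate to the metal before conversion is complete, or the electron-rich phenol may be degraded oxidatively under O2 at 80 °C. The fallback sets out from 26 and returns at 28. Kinetic deprotonation at C5' (LiN(SiMe3)2, THF, −78 °C; the benzoates are not enolisable) and trapping with PhSeCl would give the α-selenide, (2R,3R)-2-[3-(benzyloxy)-4-methoxybenzyl]-3-{[3-methoxy-4-oxo-5-(phenylselanyl)cyclohex-2-en-1-yl]methyl}butane-1,4-diyl dibenzoate F2. Oxidation (H2O2, pyridine, CH2Cl2, 0 °C) would give the corresponding selenoxide, the 5-(phenylseleninyl) compound F3. Its syn elimination should give dienone 27, which tautomerises to 28 without any transition metal or oxygen atmosphere.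

3. Step 7. Under the nitrosating conditions the oxidation may stop short of the acid, and nitrosation of the free hydroxyl or of ring A may compete. The fallback sets out from 13 and returns at 16. Deprotonation (NaOMe, MeOH, 0 °C) would give the sodium nitronate, the sodium salt of (2R,3R)-2-[3-(benzyloxy)-4-methoxybenzyl]-3-(aci-nitromethyl)hept-6-en-1-ol F4. Adding this to NH4OAc-buffered aqueous TiCl3 is a reductive Nef reaction that stops at the aldehyde oxidation level; the aldehyde would be captured by the neighbouring hydroxyl as the lactol, (3R,4R)-4-[3-(benzyloxy)-4-methoxybenzyl]-3-(but-3-en-1-yl)oxolan-2-ol F5 (both anomers), which protects C8' from epimerisation. NaBH4 in MeOH would then give diol 16 directly, bypassing lactone 15 and the LiAlH4 step.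

**Further compounds**

F1 | step 12 | (2R,3R)-2-[3-(benzyloxy)-4-methoxybenzyl]-3-{3-[(trimethylsilyl)oxy]prop-2-en-1-yl}butane-1,4-diyl dibenzoate (E/Z mixture) | COc1ccc(C[C@@H](COC(=O)c2ccccc2)[C@H](COC(=O)c2ccccc2)CC=CO[Si](C)(C)C)cc1OCc1ccccc1
F2 | step 13 | (2R,3R)-2-[3-(benzyloxy)-4-methoxybenzyl]-3-{[3-methoxy-4-oxo-5-(phenylselanyl)cyclohex-2-en-1-yl]methyl}butane-1,4-diyl dibenzoate | COc1ccc(C[C@@H](COC(=O)c2ccccc2)[C@H](COC(=O)c2ccccc2)CC2CC([Se]c3ccccc3)C(=O)C(OC)=C2)cc1OCc1ccccc1
F3 | step 13 | (2R,3R)-2-[3-(benzyloxy)-4-methoxybenzyl]-3-{[3-methoxy-4-oxo-5-(phenylseleninyl)cyclohex-2-en-1-yl]methyl}butane-1,4-diyl dibenzoate | COc1ccc(C[C@@H](COC(=O)c2ccccc2)[C@H](COC(=O)c2ccccc2)CC2CC([Se](=O)c3ccccc3)C(=O)C(OC)=C2)cc1OCc1ccccc1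
F4 | step 7 | sodium salt of (2R,3R)-2-[3-(benzyloxy)-4-methoxybenzyl]-3-(aci-nitromethyl)hept-6-en-1-ol | COc1ccc(C[C@@H](CO)[C@H](C=[N+]([O-])[O-])CCC=C)cc1OCc1ccccc1.[Na+]
F5 | step 7 | (3R,4R)-4-[3-(benzyloxy)-4-methoxybenzyl]-3-(but-3-en-1-yl)oxolan-2-ol (both anomers) | COc1ccc(C[C@H]2COC(O)[C@@H]2CCC=C)cc1OCc1ccccc1
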